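## Analysis of the target

The target is an unsymmetrical ether of two 2-(2-phenylethyl)chromones. One is a 5,6,7,8-tetrahydro-4H-chromen-4-one whose carbocycle (ring A) carries oxygen on all four sp3 carbons; it is joined through O5 to C6′ of a fully aromatic 7′-hydroxychromone. Ring A is fused to the γ-pyranone (ring B) through the sp2 carbons C4a and C8a, so the only stereocentres are C5, C6, C7 and C8, configured 5S,6S,7R,8S. O6 and O7 are cis to each other, O5 is trans to O6 and O8 is trans to O7, so O5 and O8 are cis. With C4a and C8a planar this pattern would be meso in a symmetrically substituted ring: the absolute configuration is decided only by which end of the tetrol carries the C4 carbonyl and which carries O1. The sensitive features are the C5–O and C8–O bonds, both allylic to the vinylogous ester (C5 can ionise with help from O1, C8–H is vinylogously acidic), the ease with which ring A can lose two oxygen functions to become an aromatic chromone, the reducible pyranone double bonds and the free phenol. The difficulty is to make four contiguous carbinol centres in one absolute sense while keeping their oxygens distinguishable, because one becomes an aryl ether and the two flanking carbons must become the ring fusion. The strategy rests on the C6/C7 cis-diol lying trans to the like-oriented oxygens on C5 and C8. That is the expected result when two aldehydes, each flanked by an alkoxy-bearing stereocentre of the same sense, are coupled reductively. C2 and C5 of a D-gluco chain have this relationship, and its C3 and C4 can then serve as C8a and C4a.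

## Retrosynthetic reasoning

Compounds are numbered as in the steps below.

**Protecting groups.** Target 38 is traced to 37 and then to 36 by cutting only protecting-group bonds: the acetonide on O6/O7 and the benzyl ethers on O8 and O7′. They are chosen so that the last two operations are neutral hydrogenolysis and mild aqueous acid, and nothing basic touches the deprotected ring A.

**Aryl ether.** The ether in 36 is cut at O5–C6′ and not at C5–O5. Cutting at C5 would mean substitution at a stereocentre that ionises easily. Cutting at the arene leaves C5 untouched, so its configuration is that of alcohol 26. The forward reaction has to transfer a chromon-6-yl group to a hindered secondary alkoxide at room temperature, which is what iodonium salt 34 is for. Salt 34 comes from iodide 32, whose pyranone is cut at C2′–C3′ and O1′–C2′ into ketone 29 and ester 30. Iodine is placed at the acetophenone stage (27 to 28 to 29), where substitution goes para to the free hydroxyl, the future C6′. A finished 7-alkoxychromone would react at C8′.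

**Ring B.** Alcohol 26 comes from silyl ether 25. Ring B of 25 is cut at C4–C4a and O1–C8a, which removes the whole pyranone and leaves enol ether 19 and the acylketene source 22 (from 20 by γ-benzylation). This is preferred to building ring A onto a pyranone because it reduces the problem to a carbocyclic ketone, 18, whose stereocentres can come from a cyclitol. The forward step must acylate C4a and not C8, so the enol ether has to be formed towards the methylene of 18.

**Ketone and methylene.** The C4a methylene of 18 is traced to the α-pivaloyloxy ketone 17, the ketone to alcohol 16, and that to the 4-methoxybenzyl ether 15. What is gained is a fully oxygenated cyclitol in which the protecting groups record the site of the ketone (C8a) and of the deoxygenation (C4a). That choice also fixes the enantiomer, as the analysis shows.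

**Ring A.** Acetonide 15 comes from diol 14, and in 14 the C6–C7 bond is cut to give dialdehyde 13. This is the one ring bond flanked on both sides by stereocentres that can direct its formation, and cutting it turns a cyclitol into an acyclic sugar derivative. Forward, the coupling must give the cis-diol anti to both neighbouring oxygens.

**Sugar chain.** Dialdehyde 13 comes from diol 12 by oxidation, and 12 from hemiacetal 9 by reduction, silylation of O1 and O5 together, and release of the two primary alcohols (10, 11). Opening the pyranose is what frees O5 for its own protecting group. The pattern of 8 (benzyl on O2, 4-methoxybenzyl on O3, pivaloyl on O4, silyl on O6) is assembled on the thioglycoside 1 through the 4,6-benzylidene acetal 2 and a tin-mediated alkylation at O3 (4 to 7).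

## Alternatives that were turned down

**Alternative 1:** Ring A is taken from the flat quinone A1, 2-(2-phenylethyl)chromone-5,8-dione. Cyclopentadiene A2 adds endo across C6=C7 under a chiral oxazaborolidinium Lewis acid to give adduct A3. The two new carbon–carbon bonds are not in the target: the norbornene is a temporary shield. Both ring carbonyls would be reduced from the open face, the diene expelled by retro-Diels–Alder reaction, and the regenerated C6=C7 bond dihydroxylated anti to the two carbinols.
- For: A1 is a few steps from a simple acetophenone, chirality is catalytic, and the relative configuration follows from substrate control. On step economy it is clearly stronger than a route from a sugar.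
- Against: A1 is nearly symmetric across C6=C7, and the absolute configuration depends only on telling the C5 side from the C8 side, so the catalyst must bind one of two similar carbonyls selectively.
- Against: A3 is an ene-dione with two acidic ring-fusion hydrogens and can tautomerise to the aromatic hydroquinone, which erases the stereocentres.
- Against: the retro-cycloaddition needs heat that a 5,8-dihydroxy-5,8-dihydrochromone, one dehydration from a phenol, is unlikely to survive.
- Against: the carbinols at C5 and C8 end in almost identical environments although only O5 may be arylated.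
- Comparison: the chosen strategy is longer, but it takes the absolute configuration from the chiral pool and keeps the four oxygens distinguishable from the first step.

**Alternative 2:** Both heterocycles are cut at O1–C2 and O1′–C2′. This leads to bis-ynone A4, in which a 2-acylcyclohexanone and an o-hydroxyaryl ketone each carry a 5-phenylpent-2-ynoyl group. A secondary amine would add to both ynones, and the enol and phenol oxygens would close rings B and B′ in one operation to give A5, the tetra-O-benzyl target.
- For: both phenethylpyranones are made by the same reaction at the same time, no acylketene and no separate chromone synthesis is needed, and amine-mediated ynone cyclisation is well established for chromones. In convergence at the end it is equal or better.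
- Against: A4 already holds the C5–O–aryl ether β to two carbonyl groups, with an acidic hydrogen at C4a between them, so amine base is expected to expel the aryloxide by E1cB elimination. C8 is also epimerisable next to the C8a ketone.
- Against: the strategy does not say where the four stereocentres come from, so a cyclitol synthesis of the present kind would still be needed in front of it.
- Against: a fourfold hydrogenolysis must spare two pyranones.
- Comparison: the chosen route forms the ether after ring B exists, when C4a is sp2 and no enolate can form beside C5.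

**Alternative 3:** Ring B is cut at C4–C4a and O1–C8a. The silyl enol ether A6 of a tetra-oxygenated cyclohexanone reacts with the acylketene released thermally from dioxinone A7 (the same compound as 22) in a hetero-Diels–Alder reaction, and loss of silanol gives A8.
- For: it is convergent and forms two bonds and the whole pyranone under neutral conditions. On this point it is as strong as the chosen route, which uses the same reaction in step 19.
- Against: as the organising idea it addresses the smaller risk. It presupposes A6, an enantiopure ketone with four contiguous stereocentres enolised away from an α-alkoxy carbon, and is silent on how to obtain it.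
- Comparison: the chosen strategy supplies what is missing. The pinacol closure sets the stereocentres, and the pivalate on C4a makes the methylene appear exactly where the enol ether must form.

Key step: step 12

## Route

Assumption: D-glucose enters as its commercially available phenyl 1-thio-β-D-pyranoside 1. From step 12 on, the carbocycle is numbered as in the target (C4a, C5, C6, C7, C8, C8a). TBS = tert-butyldimethylsilyl.

Step 1
Reactants: 1 phenyl 1-thio-β-D-glucopyranoside
Product: 2 phenyl 4,6-O-[(R)-benzylidene]-1-thio-β-D-glucopyranoside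
Conditions: PhCH(OMe)2, camphorsulfonic acid (cat.), MeCN, 50 °C
Reagents that add atoms: benzaldehyde dimethyl acetal COC(OC)c1ccccc1
Why: Acid-catalysed transacetalisation under thermodynamic control; the 4,6-diol gives the trans-fused six-membered acetal with equatorial phenyl and leaves O2 and O3 free.

Step 2
Reactants: 2 phenyl 4,6-O-[(R)-benzylidene]-1-thio-β-D-glucopyranoside
Product: 4 phenyl 4,6-O-benzylidene-3-O-(4-methoxybenzyl)-1-thio-β-D-glucopyranoside, via 2,3-O-dibutylstannylene acetal 3 (not isolated)
Conditions: Bu2SnO, toluene, reflux (Dean–Stark); then 4-methoxybenzyl chloride, CsF, DMF, rt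
Reagents that add atoms: 4-methoxybenzyl chloride COc1ccc(CCl)cc1
Why: Regioselective stannylene-mediated O-alkylation; in β-configured 4,6-O-benzylidene glucosides O2 has no cis-vicinal anomeric oxygen to activate it, so the tin acetal should be alkylated at O3.

Step 3
Reactants: 4 phenyl 4,6-O-benzylidene-3-O-(4-methoxybenzyl)-1-thio-β-D-glucopyranoside
Product: 5 phenyl 2-O-benzyl-4,6-O-benzylidene-3-O-(4-methoxybenzyl)-1-thio-β-D-glucopyranoside
Conditions: NaH, BnBr, Bu4NI (cat.), DMF, 0 °C → rt
Reagents that add atoms: benzyl bromide BrCc1ccccc1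
Why: Williamson etherification of the only free hydroxyl; the benzyl ether is the persistent group for the future O8.

Step 4
Reactants: 5 phenyl 2-O-benzyl-4,6-O-benzylidene-3-O-(4-methoxybenzyl)-1-thio-β-D-glucopyranoside
Product: 6 phenyl 2-O-benzyl-3-O-(4-methoxybenzyl)-1-thio-β-D-glucopyranoside
Conditions: TsOH·H2O (cat.), MeOH/CH2Cl2, rt
Reagents that add atoms: none
Why: Acid-catalysed transacetalisation to methanol removes the benzylidene acetal; the 4-methoxybenzyl ether and the thioglycoside tolerate catalytic sulfonic acid in methanol at room temperature.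

Step 5
Reactants: 6 phenyl 2-O-benzyl-3-O-(4-methoxybenzyl)-1-thio-β-D-glucopyranoside
Product: 7 phenyl 2-O-benzyl-6-O-TBS-3-O-(4-methoxybenzyl)-1-thio-β-D-glucopyranoside
Conditions: TBSCl, imidazole, CH2Cl2, 0 °C
Reagents that add atoms: tert-butyldimethylsilyl chloride CC(C)(C)[Si](C)(C)Cl
Why: Selective silylation of the primary 6-hydroxyl over the hindered secondary 4-hydroxyl.

Step 6
Reactants: 7 phenyl 2-O-benzyl-6-O-TBS-3-O-(4-methoxybenzyl)-1-thio-β-D-glucopyranoside
Product: 8 phenyl 2-O-benzyl-6-O-TBS-3-O-(4-methoxybenzyl)-4-O-pivaloyl-1-thio-β-D-glucopyranoside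
Conditions: pivaloyl chloride, DMAP, pyridine, 60 °C
Reagents that add atoms: pivaloyl chloride CC(C)(C)C(=O)Cl
Why: DMAP-catalysed acylation of the remaining 4-hydroxyl; the pivalate is chosen because it resists migration and borohydride and later serves as the leaving group on C4a.

Step 7
Reactants: 8 phenyl 2-O-benzyl-6-O-TBS-3-O-(4-methoxybenzyl)-4-O-pivaloyl-1-thio-β-D-glucopyranoside
Product: 9 2-O-benzyl-6-O-TBS-3-O-(4-methoxybenzyl)-4-O-pivaloyl-D-glucopyranose (anomeric mixture)
Conditions: N-bromosuccinimide, NaHCO3, acetone/H2O (9:1), −15 → 0 °C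
Reagents that add atoms: water O
Why: Thioglycoside hydrolysis: bromination at sulfur gives a bromosulfonium ion, and the oxocarbenium ion it releases is captured by water; the buffer protects the silyl and 4-methoxybenzyl ethers.

Step 8
Reactants: 9 2-O-benzyl-6-O-TBS-3-O-(4-methoxybenzyl)-4-O-pivaloyl-D-glucopyranose
Product: 10 2-O-benzyl-6-O-TBS-3-O-(4-methoxybenzyl)-4-O-pivaloyl-D-glucitol
Conditions: NaBH4, EtOH/THF, 0 °C → rt
Reagents that add atoms: none
Why: Borohydride reduces the open-chain aldehyde tautomer of the lactol, which makes C1 a primary alcohol and releases O5–H; the pivalate is inert to NaBH4 and its bulk should slow O4 → O5 acyl migration.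

Step 9
Reactants: 10 2-O-benzyl-6-O-TBS-3-O-(4-methoxybenzyl)-4-O-pivaloyl-D-glucitol
Product: 11 2-O-benzyl-1,5,6-tri-O-TBS-3-O-(4-methoxybenzyl)-4-O-pivaloyl-D-glucitol
Conditions: TBSOTf, 2,6-lutidine, CH2Cl2, −78 → 0 °C
Reagents that add atoms: tert-butyldimethylsilyl trifluoromethanesulfonate CC(C)(C)[Si](C)(C)OS(=O)(=O)C(F)(F)F
Why: The silyl triflate silylates both the primary 1-hydroxyl and the hindered secondary 5-hydroxyl, so O5 receives its ether in the same operation that masks C1.

Step 10
Reactants: 11 2-O-benzyl-1,5,6-tri-O-TBS-3-O-(4-methoxybenzyl)-4-O-pivaloyl-D-glucitol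
Product: 12 2-O-benzyl-5-O-TBS-3-O-(4-methoxybenzyl)-4-O-pivaloyl-D-glucitol
Conditions: HF·pyridine, pyridine, THF, 0 °C
Reagents that add atoms: none
Why: Selective desilylation: buffered fluoride should cleave the two unhindered primary silyl ethers well before the secondary one, which is flanked by the pivaloyloxy-bearing carbon.

Step 11
Reactants: 12 2-O-benzyl-5-O-TBS-3-O-(4-methoxybenzyl)-4-O-pivaloyl-D-glucitol
Product: 13 2-O-benzyl-5-O-TBS-3-O-(4-methoxybenzyl)-4-O-pivaloyl-D-gluco-hexodialdose
Conditions: Dess–Martin periodinane, NaHCO3, CH2Cl2, 0 °C → rt; used crude after aqueous work-up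
Reagents that add atoms: none
Why: Dess–Martin oxidation of both primary alcohols under neutral buffered conditions; an amine-based oxidation is avoided because the C6 aldehyde carries the pivalate in the β-position and would eliminate, and because α-alkoxy aldehydes epimerise with base.

Step 12
Reactants: 13 2-O-benzyl-5-O-TBS-3-O-(4-methoxybenzyl)-4-O-pivaloyl-D-gluco-hexodialdose
Product: 14 8-O-benzyl-5-O-TBS-8a-O-(4-methoxybenzyl)-4a-O-pivaloyl-chiro-inositol (free cis-diol at C6/C7; target numbering)
Conditions: SmI2 (0.1 M in THF, 4 equiv), t-BuOH, THF, −78 °C → rt, slow addition of 13 at high dilution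
Reagents that add atoms: none
Why: Divalent samarium transfers one electron to an aldehyde to give a samarium-bound ketyl, which adds to the second, samarium-activated aldehyde; a second electron gives the trivalent samarium diolate, which is hydrolysed on work-up. The closest known reaction type is the SmI2 pinacol cyclisation of carbohydrate-derived 1,6-dialdehydes to inositols. Ring A closes by a 6-exo-trig attack of the ketyl carbon on the other carbonyl carbon, forming the C6–C7 bond. C6 and C7 are set relative to each other by the two oxygens staying bound to samarium in the cyclic transition state, which enforces the cis-diol. Their face is set by the neighbours C5 and C8: each α-alkoxy group turns away from the adjacent samarium-bound oxygen, and because the silyloxy group on C5 and the benzyloxy group on C8 lie on the same face of the forming ring, one diastereomer satisfies both. The step needs coupling to win over α-deoxygenation and over attack on the ester, which is secured by having ethers and not esters at both α-positions, by the low temperature and by the absence of strongly activating additives. It also needs ring closure to win over intermolecular coupling, which slow addition at high dilution secures.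

Step 13
Reactants: 14 8-O-benzyl-5-O-TBS-8a-O-(4-methoxybenzyl)-4a-O-pivaloyl-chiro-inositol
Product: 15 6,7-O-isopropylidene derivative of 14
Conditions: 2,2-dimethoxypropane, pyridinium p-toluenesulfonate (cat.), CH2Cl2, rt
Reagents that add atoms: 2,2-dimethoxypropane COC(C)(C)OC
Why: Acetonide formation on the cis-1,2-diol; mild acid leaves the silyl and 4-methoxybenzyl ethers intact.

Step 14
Reactants: 15 6,7-O-isopropylidene derivative of 14
Product: 16 8-O-benzyl-6,7-O-isopropylidene-5-O-TBS-4a-O-pivaloyl-chiro-inositol (free 8a-OH)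
Conditions: DDQ, CH2Cl2/pH 7 buffer (10:1), 0 °C
Reagents that add atoms: none
Why: Oxidative cleavage of the electron-rich 4-methoxybenzyl ether by hydride abstraction and hydrolysis; the benzyl ether reacts much more slowly and the buffer protects the acetonide.

Step 15
Reactants: 16 8-O-benzyl-6,7-O-isopropylidene-5-O-TBS-4a-O-pivaloyl-chiro-inositol
Product: 17 8-O-benzyl-6,7-O-isopropylidene-5-O-TBS-4a-O-pivaloyl-inosose (carbonyl at C8a)
Conditions: Dess–Martin periodinane, NaHCO3, CH2Cl2, rt
Reagents that add atoms: none
Why: Dess–Martin oxidation of the hindered secondary alcohol under non-basic conditions, so that neither α-stereocentre epimerises and no β-oxygen is eliminated.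

Step 16
Reactants: 17 8-O-benzyl-6,7-O-isopropylidene-5-O-TBS-4a-O-pivaloyl-inosose
Product: 18 2-(benzyloxy)-5-(TBS-oxy)-3,4-(isopropylidenedioxy)cyclohexanone (C8a ketone; C4a methylene)
Conditions: SmI2 (2.2 equiv), THF/MeOH, −78 °C
Reagents that add atoms: none
Why: Reductive cleavage of an α-acyloxy ketone by SmI2: the ketyl takes up a second electron and expels the α-carboxylate, and the samarium enolate is protonated by methanol. The pivalate is a far better leaving group than the α-benzyloxy group, and the silyloxy group on C5 is a poor β-leaving group for the enolate.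

Step 17
Reactants: 18 2-(benzyloxy)-5-(TBS-oxy)-3,4-(isopropylidenedioxy)cyclohexanone
Product: 19 trimethylsilyl enol ether of 18 (C8a=C4a; OSiMe3 on C8a)
Conditions: Me3SiCl, LiN(SiMe3)2, THF, −78 °C (in situ quench); non-aqueous work-up
Reagents that add atoms: chlorotrimethylsilane C[Si](C)(C)Cl
Why: Kinetic deprotonation at the unsubstituted α-methylene in the presence of the silylating agent fixes the enol ether towards C4a; the alkoxy-bearing C8 is deprotonated more slowly, so its configuration and the β-oxygen on C7 are not put at risk.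

Step 18
Reactants: 20 2,2,6-trimethyl-4H-1,3-dioxin-4-one
Product: 22 2,2-dimethyl-6-(2-phenylethyl)-4H-1,3-dioxin-4-one, via lithium dienolate 21 (not isolated)
Conditions: LiN(i-Pr)2, THF, −78 °C; then BnBr, HMPA, −78 → −40 °C
Reagents that add atoms: benzyl bromide BrCc1ccccc1
Why: γ-Deprotonation of the vinylogous ester and alkylation of the dienolate at the γ-carbon by a reactive benzylic halide.

Step 19
Reactants: 19 trimethylsilyl enol ether of 18; 22 2,2-dimethyl-6-(2-phenylethyl)-4H-1,3-dioxin-4-one
Product: 25 8-O-benzyl-6,7-O-isopropylidene-5-O-TBS-5,6,7,8-tetrahydroxy-2-(2-phenylethyl)-5,6,7,8-tetrahydrochromone, via acylketene 23 (not isolated), via silyloxydihydropyranone 24 (not isolated)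
Conditions: toluene, 110 °C; then CF3CO2H (cat.), CH2Cl2, 0 °C
Reagents that add atoms: none
Why: Retro-[4+2] cleavage of the dioxinone releases acetone and the acylketene, which undergoes a hetero-Diels–Alder reaction with the enol ether (ketene carbon to the nucleophilic C4a, acyl oxygen to C8a), as known for acylketenes and enol ethers. Acid-induced loss of silanol from the ketal-type adduct then gives the γ-pyranone; no stereocentre is made, since C4a becomes sp2.

Step 20
Reactants: 25 8-O-benzyl-6,7-O-isopropylidene-5-O-TBS-5,6,7,8-tetrahydroxy-2-(2-phenylethyl)-5,6,7,8-tetrahydrochromone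
Product: 26 8-O-benzyl-6,7-O-isopropylidene-5,6,7,8-tetrahydroxy-2-(2-phenylethyl)-5,6,7,8-tetrahydrochromone (free 5-OH)
Conditions: HF·pyridine, pyridine, THF, 0 °C → rt
Reagents that add atoms: none
Why: Fluoride cleavage of the silyl ether under buffered, non-basic conditions that spare the acetonide, the benzyl ether and the base-sensitive ring A.

Step 21
Reactants: 27 2',4'-dihydroxyacetophenone
Product: 28 1-[4-(benzyloxy)-2-hydroxyphenyl]ethanone
Conditions: BnBr, K2CO3, acetone, reflux
Reagents that add atoms: benzyl bromide BrCc1ccccc1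
Why: Williamson etherification selective for the 4-hydroxyl, because the 2-hydroxyl is hydrogen-bonded to the acetyl group.

Step 22
Reactants: 28 1-[4-(benzyloxy)-2-hydroxyphenyl]ethanone
Product: 29 1-[4-(benzyloxy)-2-hydroxy-5-iodophenyl]ethanone
Conditions: N-iodosuccinimide, CF3CO2H (cat.), MeCN, rt
Reagents that add atoms: N-iodosuccinimide O=C1CCC(=O)N1I
Why: Electrophilic aromatic iodination para to the free phenol and ortho to the benzyloxy group; the position between the two oxygens is the more hindered one.

Step 23
Reactants: 29 1-[4-(benzyloxy)-2-hydroxy-5-iodophenyl]ethanone; 30 ethyl 3-phenylpropanoate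
Product: 32 7-(benzyloxy)-6-iodo-2-(2-phenylethyl)-4H-chromen-4-one, via 1,3-diketone 31 (not isolated)
Conditions: NaH, THF, reflux; then conc. HCl, MeOH, 60 °C
Reagents that add atoms: none
Why: Crossed Claisen condensation of the ketone enolate with the ester, followed by acid-catalysed cyclodehydration of the 1,3-diketone onto the phenol, the standard chromone synthesis.

Step 24
Reactants: 32 7-(benzyloxy)-6-iodo-2-(2-phenylethyl)-4H-chromen-4-one
Product: 34 [7-(benzyloxy)-4-oxo-2-(2-phenylethyl)-4H-chromen-6-yl](2,4,6-trimethoxyphenyl)iodonium tosylate, via hydroxy(tosyloxy)iodoarene 33 (not isolated)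
Conditions: 3-chloroperbenzoic acid, TsOH·H2O, MeCN, 55 °C; then 1,3,5-trimethoxybenzene, rt
Reagents that add atoms: 1,3,5-trimethoxybenzene COc1cc(OC)cc(OC)c1; 4-methylbenzenesulfonic acid Cc1ccc(cc1)S(=O)(=O)O
Why: One-pot synthesis of an unsymmetrical diaryliodonium salt: the aryl iodide is oxidised to trivalent iodine, which then substitutes the very electron-rich trimethoxybenzene; the electron-poor chromone double bond is not epoxidised.

Step 25
Reactants: 26 8-O-benzyl-6,7-O-isopropylidene-5,6,7,8-tetrahydroxy-2-(2-phenylethyl)-5,6,7,8-tetrahydrochromone; 34 [7-(benzyloxy)-4-oxo-2-(2-phenylethyl)-4H-chromen-6-yl](2,4,6-trimethoxyphenyl)iodonium tosylate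
Product: 36 5-O-[7-(benzyloxy)-4-oxo-2-(2-phenylethyl)-4H-chromen-6-yl] ether of 26, via sodium alkoxide 35 (not isolated)
Conditions: NaH (1.0 equiv), toluene/THF, 0 °C; then 34, rt
Reagents that add atoms: none
Why: Metal-free O-arylation of an aliphatic alkoxide with a diaryliodonium salt: the alkoxide binds to iodine and ligand coupling transfers the chromonyl group, while the electron-rich trimethoxyphenyl group stays on iodine. The C5–O bond is not broken, so C5 keeps its configuration.

Step 26
Reactants: 36 5-O-[7-(benzyloxy)-4-oxo-2-(2-phenylethyl)-4H-chromen-6-yl] ether of 26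
Product: 37 6,7-O-isopropylidene derivative of the target (free 8-OH; free 7′-OH)
Conditions: H2 (1 atm), Pd/C, EtOAc, rt, stopped at full conversion
Reagents that add atoms: none
Why: Hydrogenolysis of the two primary benzyl ethers, which should be faster than cleavage of the hindered secondary C5–O aryl ether or saturation of either pyranone.

Step 27
Reactants: 37 6,7-O-isopropylidene derivative of the target
Product: 38 6-{[(5S,6S,7R,8S)-6,7,8-trihydroxy-4-oxo-2-(2-phenylethyl)-5,6,7,8-tetrahydro-4H-chromen-5-yl]oxy}-7-hydroxy-2-(2-phenylethyl)-4H-chromen-4-one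
Conditions: AcOH/H2O (4:1), 45 °C
Reagents that add atoms: none
Why: Mild acid hydrolysis of the cis-fused acetonide; weak aqueous acid is chosen to avoid ionisation at C5.

## Compound list

1 | phenyl 1-thio-β-D-glucopyranoside | OC[C@H]1O[C@@H](Sc2ccccc2)[C@H](O)[C@@H](O)[C@@H]1O | starting material
2 | phenyl 4,6-O-[(R)-benzylidene]-1-thio-β-D-glucopyranoside | c1ccccc1[C@@H]2OC[C@H]3O[C@@H](Sc4ccccc4)[C@H](O)[C@@H](O)[C@@H]3O2 | intermediate
3 | phenyl 4,6-O-benzylidene-2,3-O-(dibutylstannylene)-1-thio-β-D-glucopyranoside | c1ccccc1[C@@H]2OC[C@H]3O[C@@H](Sc4ccccc4)[C@H](O5)[C@@H](O[Sn]5(CCCC)CCCC)[C@@H]3O2 | intermediate (not isolated)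
4 | phenyl 4,6-O-benzylidene-3-O-(4-methoxybenzyl)-1-thio-β-D-glucopyranoside | c1ccccc1[C@@H]2OC[C@H]3O[C@@H](Sc4ccccc4)[C@H](O)[C@@H](OCc4ccc(OC)cc4)[C@@H]3O2 | intermediate
5 | phenyl 2-O-benzyl-4,6-O-benzylidene-3-O-(4-methoxybenzyl)-1-thio-β-D-glucopyranoside | c1ccccc1[C@@H]2OC[C@H]3O[C@@H](Sc4ccccc4)[C@H](OCc4ccccc4)[C@@H](OCc4ccc(OC)cc4)[C@@H]3O2 | intermediate
6 | phenyl 2-O-benzyl-3-O-(4-methoxybenzyl)-1-thio-β-D-glucopyranoside | OC[C@H]1O[C@@H](Sc2ccccc2)[C@H](OCc2ccccc2)[C@@H](OCc2ccc(OC)cc2)[C@@H]1O | intermediate
7 | phenyl 2-O-benzyl-6-O-(tert-butyldimethylsilyl)-3-O-(4-methoxybenzyl)-1-thio-β-D-glucopyranoside | CC(C)(C)[Si](C)(C)OC[C@H]1O[C@@H](Sc2ccccc2)[C@H](OCc2ccccc2)[C@@H](OCc2ccc(OC)cc2)[C@@H]1O | intermediate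
8 | phenyl 2-O-benzyl-6-O-(tert-butyldimethylsilyl)-3-O-(4-methoxybenzyl)-4-O-pivaloyl-1-thio-β-D-glucopyranoside | CC(C)(C)[Si](C)(C)OC[C@H]1O[C@@H](Sc2ccccc2)[C@H](OCc2ccccc2)[C@@H](OCc2ccc(OC)cc2)[C@@H]1OC(=O)C(C)(C)C | intermediate
9 | 2-O-benzyl-6-O-(tert-butyldimethylsilyl)-3-O-(4-methoxybenzyl)-4-O-pivaloyl-D-glucopyranose (anomeric mixture) | CC(C)(C)[Si](C)(C)OC[C@H]1OC(O)[C@H](OCc2ccccc2)[C@@H](OCc2ccc(OC)cc2)[C@@H]1OC(=O)C(C)(C)C | intermediate
10 | 2-O-benzyl-6-O-(tert-butyldimethylsilyl)-3-O-(4-methoxybenzyl)-4-O-pivaloyl-D-glucitol | OC[C@H](OCc1ccccc1)[C@@H](OCc1ccc(OC)cc1)[C@H](OC(=O)C(C)(C)C)[C@H](O)CO[Si](C)(C)C(C)(C)C | intermediate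
11 | 2-O-benzyl-1,5,6-tri-O-(tert-butyldimethylsilyl)-3-O-(4-methoxybenzyl)-4-O-pivaloyl-D-glucitol | CC(C)(C)[Si](C)(C)OC[C@H](OCc1ccccc1)[C@@H](OCc1ccc(OC)cc1)[C@H](OC(=O)C(C)(C)C)[C@H](O[Si](C)(C)C(C)(C)C)CO[Si](C)(C)C(C)(C)C | intermediate
12 | 2-O-benzyl-5-O-(tert-butyldimethylsilyl)-3-O-(4-methoxybenzyl)-4-O-pivaloyl-D-glucitol | OC[C@H](OCc1ccccc1)[C@@H](OCc1ccc(OC)cc1)[C@H](OC(=O)C(C)(C)C)[C@H](O[Si](C)(C)C(C)(C)C)CO | intermediate
13 | 2-O-benzyl-5-O-(tert-butyldimethylsilyl)-3-O-(4-methoxybenzyl)-4-O-pivaloyl-D-gluco-hexodialdose | O=C[C@H](OCc1ccccc1)[C@@H](OCc1ccc(OC)cc1)[C@H](OC(=O)C(C)(C)C)[C@H](O[Si](C)(C)C(C)(C)C)C=O | intermediate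
14 | protected chiro-inositol, target numbering: C5 OTBS, C4a O-pivaloyl, C8a O-(4-methoxybenzyl), C8 O-benzyl, C6 and C7 free OH; O5, O4a and O8 on one face, O6, O7 and O8a on the other | O[C@H]1[C@@H](O)[C@H](OCc2ccccc2)[C@@H](OCc2ccc(OC)cc2)[C@H](OC(=O)C(C)(C)C)[C@@H]1O[Si](C)(C)C(C)(C)C | intermediate
15 | 6,7-O-isopropylidene derivative of 14 | CC1(C)O[C@H]2[C@@H](O1)[C@H](OCc3ccccc3)[C@@H](OCc3ccc(OC)cc3)[C@H](OC(=O)C(C)(C)C)[C@@H]2O[Si](C)(C)C(C)(C)C | intermediate
16 | 8a-alcohol: 15 without the 4-methoxybenzyl group | CC1(C)O[C@H]2[C@@H](O1)[C@H](OCc3ccccc3)[C@@H](O)[C@H](OC(=O)C(C)(C)C)[C@@H]2O[Si](C)(C)C(C)(C)C | intermediate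
17 | C8a ketone with pivaloyloxy on C4a, benzyloxy on C8, OTBS on C5, acetonide on O6/O7 (configuration as in 15) | CC1(C)O[C@H]2[C@@H](O1)[C@H](OCc3ccccc3)C(=O)[C@H](OC(=O)C(C)(C)C)[C@@H]2O[Si](C)(C)C(C)(C)C | intermediate
18 | 2-(benzyloxy)-5-[(tert-butyldimethylsilyl)oxy]-3,4-(isopropylidenedioxy)cyclohexanone; C8a ketone, C4a methylene, configuration at C5–C8 as in 38 | CC1(C)O[C@H]2[C@@H](O1)[C@H](OCc3ccccc3)C(=O)C[C@@H]2O[Si](C)(C)C(C)(C)C | intermediate
19 | trimethylsilyl enol ether of 18, double bond C8a=C4a | CC1(C)O[C@H]2[C@@H](O1)[C@H](OCc3ccccc3)C(O[Si](C)(C)C)=C[C@@H]2O[Si](C)(C)C(C)(C)C | intermediate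
20 | 2,2,6-trimethyl-4H-1,3-dioxin-4-one | CC1=CC(=O)OC(C)(C)O1 | starting material
21 | lithium dienolate of 20 (lithium 2,2-dimethyl-6-methylidene-6H-1,3-dioxin-4-olate) | [Li+].C=C1C=C([O-])OC(C)(C)O1 | intermediate (not isolated)
22 | 2,2-dimethyl-6-(2-phenylethyl)-4H-1,3-dioxin-4-one | CC1(C)OC(=O)C=C(CCc2ccccc2)O1 | intermediate
23 | 5-phenylpent-1-ene-1,3-dione (acylketene) | O=C=CC(=O)CCc1ccccc1 | intermediate (not isolated)
24 | hetero-Diels–Alder adduct: 8a-(trimethylsilyloxy)-4a,8a-dihydro precursor of 25 (C4a and C8a unassigned) | CC1(C)O[C@H]2[C@@H](O1)[C@H](OCc3ccccc3)C3(O[Si](C)(C)C)OC(CCc4ccccc4)=CC(=O)C3[C@@H]2O[Si](C)(C)C(C)(C)C | intermediate (not isolated)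
25 | 8-(benzyloxy)-5-[(tert-butyldimethylsilyl)oxy]-6,7-(isopropylidenedioxy)-2-(2-phenylethyl)-5,6,7,8-tetrahydro-4H-chromen-4-one, configuration at C5–C8 as in 38 | O=c1cc(CCc2ccccc2)oc2c1[C@H](O[Si](C)(C)C(C)(C)C)[C@@H](O3)[C@@H](OC3(C)C)[C@@H]2OCc1ccccc1 | intermediate
26 | 8-(benzyloxy)-5-hydroxy-6,7-(isopropylidenedioxy)-2-(2-phenylethyl)-5,6,7,8-tetrahydro-4H-chromen-4-one, configuration as in 38 | O=c1cc(CCc2ccccc2)oc2c1[C@H](O)[C@@H](O3)[C@@H](OC3(C)C)[C@@H]2OCc1ccccc1 | intermediate
27 | 2',4'-dihydroxyacetophenone | CC(=O)c1ccc(O)cc1O | starting material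
28 | 1-[4-(benzyloxy)-2-hydroxyphenyl]ethanone | CC(=O)c1ccc(OCc2ccccc2)cc1O | intermediate
29 | 1-[4-(benzyloxy)-2-hydroxy-5-iodophenyl]ethanone | CC(=O)c1cc(I)c(OCc2ccccc2)cc1O | intermediate
30 | ethyl 3-phenylpropanoate | CCOC(=O)CCc1ccccc1 | starting material
31 | 1-[4-(benzyloxy)-2-hydroxy-5-iodophenyl]-5-phenylpentane-1,3-dione | O=C(CC(=O)CCc1ccccc1)c1cc(I)c(OCc2ccccc2)cc1O | intermediate (not isolated)
32 | 7-(benzyloxy)-6-iodo-2-(2-phenylethyl)-4H-chromen-4-one | O=c1cc(CCc2ccccc2)oc2cc(OCc3ccccc3)c(I)cc12 | intermediate
33 | 7-(benzyloxy)-6-[hydroxy(tosyloxy)iodo]-2-(2-phenylethyl)-4H-chromen-4-one | Cc1ccc(cc1)S(=O)(=O)OI(O)c1cc2c(=O)cc(CCc3ccccc3)oc2cc1OCc1ccccc1 | intermediate (not isolated)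
34 | [7-(benzyloxy)-4-oxo-2-(2-phenylethyl)-4H-chromen-6-yl](2,4,6-trimethoxyphenyl)iodonium 4-methylbenzenesulfonate | COc1cc(OC)c([I+]c2cc3c(=O)cc(CCc4ccccc4)oc3cc2OCc2ccccc2)c(OC)c1.Cc1ccc(cc1)S(=O)(=O)[O-] | intermediate
35 | sodium 5-alkoxide of 26 | O=c1cc(CCc2ccccc2)oc2c1[C@H]([O-])[C@@H](O3)[C@@H](OC3(C)C)[C@@H]2OCc1ccccc1.[Na+] | intermediate (not isolated)
36 | 8-O-benzyl-6,7-O-isopropylidene-7′-O-benzyl derivative of 38 | O=c1cc(CCc2ccccc2)oc2c1[C@H](Oc1cc3c(=O)cc(CCc4ccccc4)oc3cc1OCc1ccccc1)[C@@H](O3)[C@@H](OC3(C)C)[C@@H]2OCc1ccccc1 | intermediate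
37 | 6,7-O-isopropylidene derivative of 38 | O=c1cc(CCc2ccccc2)oc2c1[C@H](Oc1cc3c(=O)cc(CCc4ccccc4)oc3cc1O)[C@@H](O3)[C@@H](OC3(C)C)[C@@H]2O | intermediate
38 | 6-{[(5S,6S,7R,8S)-6,7,8-trihydroxy-4-oxo-2-(2-phenylethyl)-5,6,7,8-tetrahydro-4H-chromen-5-yl]oxy}-7-hydroxy-2-(2-phenylethyl)-4H-chromen-4-one | O=c1cc(CCc2ccccc2)oc2c1[C@H](Oc1cc3c(=O)cc(CCc4ccccc4)oc3cc1O)[C@@H](O)[C@@H](O)[C@@H]2O | target

## Step count and least certain steps

Total: 27 steps. Longest linear sequence: 22 steps (steps 1–17, 19, 20, 25, 26, 27).

**Step 12 (key step).** The ketyls may be reduced further to the diol 12 or couple between molecules instead of closing the ring. The bulky silyl ether and the pivalate may distort the samarium-bridged transition state and lower the facial selectivity. The α-alkoxy aldehydes may epimerise or the pivalate may be lost by β-elimination before coupling. Fallback: from 13, double Wittig methylenation (Ph3P=CH2, THF, −78 → 0 °C) would give the 1,7-diene F1. Ring-closing metathesis with the second-generation Grubbs catalyst (CH2Cl2, 40 °C) would give the cyclohexene F2. Dihydroxylation with catalytic OsO4 and N-methylmorpholine N-oxide should take place on the face opposite the two allylic oxygen substituents, which lie on the same face, and so return to the route at 14.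

**Step 16.** Electron transfer may also cleave the benzyloxy group on C8, because both α-C–O bonds can align with the ketyl equally well and the selectivity rests only on leaving-group ability. The samarium enolate may expel the silyloxy group from C5, or the ketone may be reduced to the alcohol. Fallback: from 15, removal of the pivalate with i-Bu2AlH (CH2Cl2, −78 °C) would give the alcohol F3, and phenyl chlorothionoformate with pyridine and DMAP the thionocarbonate F4. Barton–McCombie deoxygenation (Bu3SnH, AIBN, toluene, 100 °C) would give the deoxy compound F5, oxidative removal of the 4-methoxybenzyl group with DDQ the alcohol F6, and Dess–Martin oxidation returns to the route at 18.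

**Step 19 (with the regiochemistry set in step 17).** The enol ether is hindered on both sides, so the acylketene may dimerise or be consumed by adventitious water before it is trapped. Acylation without ring closure, or loss of the C5 silyloxy group from the adduct instead of silanol, would also lower the outcome. Fallback: from 18, the lithium enolate (LiN(SiMe3)2, THF, −78 °C) would be added to 5-phenylpent-2-ynal F7, made from 4-phenylbut-1-yne by lithiation with n-BuLi and formylation with DMF, to give the aldol F8. Dess–Martin oxidation would give the β-diketone F9, and 6-endo cycloisomerisation of its enol onto the ynone (Ph3PAuNTf2 cat., CH2Cl2, rt) returns to the route at 25.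

**Step 25.** The alkoxide may act as a base: deprotonation at C8 starts eliminations that end in an aromatic chromone. The iodonium salt may lose its ortho hydrogen to give an aryne and hence regioisomeric ethers, the wrong aryl group may be transferred, or the hindered alkoxide may react too slowly. Fallback: from 26 and the iodide 32, palladium-catalysed C–O cross-coupling ([(allyl)PdCl]2, RockPhos, Cs2CO3, toluene, 90 °C) would give 36 directly. No stoichiometric alkoxide and no iodonium salt are involved, and no new compound is made.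

**Step 26.** Hydrogenolysis may also cleave the C5–O aryl ether, which is allylic to ring B, or saturate the C2=C3 bond of the non-aromatic pyranone if the reaction runs too long. Fallback: from 36, Lewis-acid debenzylation with BCl3 and pentamethylbenzene as cation scavenger (CH2Cl2, −78 °C, methanol quench) would remove both benzyl ethers and the acetonide without hydrogen and arrive at 38 directly, bypassing 37.

## Further compounds

F1 | step 12 | 3-O-benzyl-6-O-(tert-butyldimethylsilyl)-4-O-(4-methoxybenzyl)-5-O-pivaloyl-1,2,7,8-tetradeoxy-D-gluco-octa-1,7-dienitol | C=C[C@H](OCc1ccccc1)[C@@H](OCc1ccc(OC)cc1)[C@H](OC(=O)C(C)(C)C)[C@H](O[Si](C)(C)C(C)(C)C)C=C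
F2 | step 12 | cyclohex-6-ene (target numbering C6=C7) with C5 OTBS, C4a O-pivaloyl, C8a O-(4-methoxybenzyl), C8 O-benzyl, configuration as in 14 | C1=C[C@H](OCc2ccccc2)[C@@H](OCc2ccc(OC)cc2)[C@H](OC(=O)C(C)(C)C)[C@@H]1O[Si](C)(C)C(C)(C)C
F3 | step 16 | 4a-alcohol: 15 without the pivaloyl group | CC1(C)O[C@H]2[C@@H](O1)[C@H](OCc3ccccc3)[C@@H](OCc3ccc(OC)cc3)[C@H](O)[C@@H]2O[Si](C)(C)C(C)(C)C
F4 | step 16 | 4a-O-(phenoxythiocarbonyl) derivative of F3 | CC1(C)O[C@H]2[C@@H](O1)[C@H](OCc3ccccc3)[C@@H](OCc3ccc(OC)cc3)[C@H](OC(=S)Oc3ccccc3)[C@@H]2O[Si](C)(C)C(C)(C)C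
F5 | step 16 | 4a-deoxy compound with 8a-O-(4-methoxybenzyl), 8-O-benzyl, 5-O-TBS and 6,7-acetonide | CC1(C)O[C@H]2[C@@H](O1)[C@H](OCc3ccccc3)[C@@H](OCc3ccc(OC)cc3)C[C@@H]2O[Si](C)(C)C(C)(C)C
F6 | step 16 | 4a-deoxy 8a-alcohol | CC1(C)O[C@H]2[C@@H](O1)[C@H](OCc3ccccc3)[C@@H](O)C[C@@H]2O[Si](C)(C)C(C)(C)C
F7 | step 19 | 5-phenylpent-2-ynal | O=CC#CCCc1ccccc1
F8 | step 19 | aldol adduct of 18 at C4a with F7 (C4a and carbinol carbon unassigned) | CC1(C)O[C@H]2[C@@H](O1)[C@H](OCc3ccccc3)C(=O)C(C(O)C#CCCc3ccccc3)[C@@H]2O[Si](C)(C)C(C)(C)C
F9 | step 19 | 4a-(5-phenylpent-2-ynoyl) derivative of 18 (β-diketone) | CC1(C)O[C@H]2[C@@H](O1)[C@H](OCc3ccccc3)C(=O)C(C(=O)C#CCCc3ccccc3)[C@@H]2O[Si](C)(C)C(C)(C)C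
F0 | step 25 | none | none
F0 | step 26 | none | none
A1 | alternative 1 | 2-(2-phenylethyl)-4H-chromene-4,5,8-trione | O=C1C=CC(=O)C2=C1C(=O)C=C(CCc1ccccc1)O2
A2 | alternative 1 | cyclopenta-1,3-diene | C1=CCC=C1
A3 | alternative 1 | endo cyclopentadiene adduct of A1 at C6 and C7 | O=C1[C@@H]2[C@@H]3C=C[C@@H](C3)[C@@H]2C(=O)C2=C1C(=O)C=C(CCc1ccccc1)O2
A4 | alternative 2 | bis(5-phenylpent-2-ynoyl) precursor: tri-O-benzyl 2-acylcyclohexanone carrying the O5 aryl ether of a 2-hydroxy-4-(benzyloxy)aryl ynone | O=C(C#CCCc1ccccc1)C1C(=O)[C@@H](OCc2ccccc2)[C@H](OCc2ccccc2)[C@H](OCc2ccccc2)[C@H]1Oc1cc(C(=O)C#CCCc2ccccc2)c(O)cc1OCc1ccccc1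
A5 | alternative 2 | 6,7,8,7′-tetra-O-benzyl derivative of the target | O=c1cc(CCc2ccccc2)oc2c1[C@H](Oc1cc3c(=O)cc(CCc4ccccc4)oc3cc1OCc1ccccc1)[C@@H](OCc1ccccc1)[C@@H](OCc1ccccc1)[C@@H]2OCc1ccccc1
A6 | alternative 3 | trimethylsilyl enol ether of the 5-O-TBS-6,7,8-tri-O-benzyl cyclohexanone | C[Si](C)(C)OC1=C[C@H](O[Si](C)(C)C(C)(C)C)[C@@H](OCc2ccccc2)[C@@H](OCc2ccccc2)[C@@H]1OCc1ccccc1
A7 | alternative 3 | 2,2-dimethyl-6-(2-phenylethyl)-4H-1,3-dioxin-4-one | CC1(C)OC(=O)C=C(CCc2ccccc2)O1
A8 | alternative 3 | 6,7,8-tris(benzyloxy)-5-[(tert-butyldimethylsilyl)oxy]-2-(2-phenylethyl)-5,6,7,8-tetrahydro-4H-chromen-4-one | O=c1cc(CCc2ccccc2)oc2c1[C@H](O[Si](C)(C)C(C)(C)C)[C@@H](OCc1ccccc1)[C@@H](OCc1ccccc1)[C@@H]2OCc1ccccc1
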